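A direct plan would join two bromoarenes by SNAr and then trade a formyl group for the hydroxyl group.
It would O-formylate the ring B phenol to 2,4-dibromophenyl formate A1 and deprotonate 1,2-dibromo-4-fluorobenzene A2 between F and Br with LiN(iPr)2; the aryllithium from A2 would take the formyl group of A1 and give 2,3-dibromo-6-fluorobenzaldehyde A3.
The phenoxide set free would displace the fluoride of A3 to give 2,3-dibromo-6-(2,4-dibromophenoxy)benzaldehyde A4, and a Dakin-type Baeyer–Villiger oxidation of A4 would turn CHO into OH.
Weak, the lithiation of A2 with formyl transfer: an aryllithium flanked by F and Br can lose lithium halide to an aryne or undergo halogen dance, and the formate A1 can be attacked twice.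
Weak, the SNAr ring union to A4: a hindered, weakly nucleophilic phenoxide would have to choose C–F over the ortho C–Br bond that the aldehyde of A3 activates as well, in one pot and at a fixed 1:1 ratio of the partners.
Weak, the formyl excision from A4: in a di-ortho-substituted, electron-poor benzaldehyde hydride migration (oxidation to the carboxylic acid) competes with aryl migration, and the carbon is put in only to be cut out again.

**Retrosynthetic overview** (ring A: C1 OH, C2 Br, C3 Br, C4 H, C5 H, C6 OAr; ring B: the 2,4-dibromophenyl group)
Ring A is cut at C1–C2 and C5–C6. C2(Br)–C3(Br)–C4(H)–C5(H) is the diene of 3,4-dibromo-2H-pyran-2-one; C1(OH) and C6(OAr) are the carboxyl and α-carbons of (2,4-dibromophenoxy)acetic acid, used as its bis-silyl ketene acetal.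
Ring B is bought with both bromines. Ring A is closed last by a pyranone Diels–Alder reaction with inverse electron demand that loses CO2 and silanol, so the diaryl ether arises from an alkyl aryl ether and no C–O bond is ever made at an arene.
The ring A bromines are set on the pyranone by enol chemistry (C3 bromination, C4 deoxybromination), which fixes the 2,3-pattern.
The design needs no aryllithium next to bromine, no SNAr choice between halides and no carbon that is put in and cut out: the phenol carbon is the acid carbon.

Key step: step 5

Assumption: 4-hydroxy-2H-pyran-2-one (5), the 6-unsubstituted relative of triacetic acid lactone, is taken as a catalogue compound.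

Step 1
Reactants: 1 2,4-dibromophenol
Product: 2 (2,4-dibromophenoxy)acetic acid
Conditions: ClCH2CO2H (1.5 equiv), NaOH (3.2 equiv), H2O, 100 °C, 4 h; then HCl (aq) to pH 1
Reagents that add atoms: chloroacetic acid, OC(=O)CCl
Why: Williamson ether synthesis: the fully ionized phenol (pKa near 8) displaces chloride from chloroacetate by SN2, the way aryloxyacetic acids are made on scale; no stereocenter is formed.

Step 2
Reactants: 2 (2,4-dibromophenoxy)acetic acid
Product: 4 2-(2,4-dibromophenoxy)-1,1-bis(trimethylsilyloxy)ethene, via silyl ester 3 (not isolated)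
Conditions: KN(SiMe3)2 (1.0 equiv), THF, 0 °C, then Me3SiCl (2.4 equiv), rt, 1 h; then KN(SiMe3)2 (1.15 equiv), −78 °C → rt; pentane, filtration under argon, used crude
Reagents that add atoms: chlorotrimethylsilane, C[Si](C)(C)Cl
Why: O-silylation of the carboxylate and then of the ester enolate under internal-quench conditions (as for Ireland–Claisen silyl ketene acetals) should give the bis-silyl ketene acetal, which has two identical silyloxy groups and hence no alkene geometry; the silylamide base neither exchanges nor metalates the bromoarene.

Step 3
Reactants: 5 4-hydroxy-2H-pyran-2-one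
Product: 6 3-bromo-4-hydroxy-2H-pyran-2-one
Conditions: N-bromosuccinimide (1.0 equiv), MeCN, 0 °C → rt, 2 h
Reagents that add atoms: N-bromosuccinimide, O=C1CCC(=O)N1Br
Why: Electrophilic bromination of the vinylogous acid at C3, the enol carbon between the lactone carbonyl and C4–OH (the position taken in 4-hydroxycoumarin and triacetic acid lactone); one equivalent at 0 °C should leave C5 untouched.

Step 4
Reactants: 6 3-bromo-4-hydroxy-2H-pyran-2-one
Product: 7 3,4-dibromo-2H-pyran-2-one
Conditions: PBr3 (1.3 equiv), DMF, 0 → 60 °C, 3 h
Reagents that add atoms: phosphorus tribromide, BrP(Br)Br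
Why: Vilsmeier–Haack-type deoxybromination: the bromoiminium salt from DMF and PBr3 activates the C4 oxygen of the vinylogous acid and bromide enters by addition–elimination, the usual way from 4-hydroxy-2-pyranones to 4-bromo-2-pyranones.

Step 5
Reactants: 7 3,4-dibromo-2H-pyran-2-one; 4 2-(2,4-dibromophenoxy)-1,1-bis(trimethylsilyloxy)ethene
Product: 11 2,3-dibromo-6-(2,4-dibromophenoxy)phenol, via bicyclic lactone 8 (not isolated), via ketal diene 9 (not isolated), via aryl silyl ether 10 (not isolated)
Conditions: 4 (1.5 equiv), toluene, 90 °C, 16 h; then 140 °C (sealed tube), 4 h; then 1 M HCl, THF, rt, 30 min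
Reagents that add atoms: none
Why: Diels–Alder reaction with inverse electron demand between the electron-poor 2-pyranone diene (C3–C6 of 7) and the electron-rich ketene acetal 4, then retro-Diels–Alder loss of CO2 and aromatization; the closest known reaction type is the conversion of bromo- and acyl-2-pyranones into aryl ethers with vinyl ethers and ketene acetals, in which the acetal serves as an alkyne equivalent. Ring A closes as a six-membered carbocycle by a concerted, asynchronous (4+2) cycloaddition that forms C5–C6 and C1–C2 of the target: the nucleophilic CH(OAr) carbon of 4 should bond to C6 of 7, the unsubstituted and most electrophilic diene terminus, and the acetal carbon to the bromine-bearing C3, which gives lactone 8. Cycloreversion of 8 at 140 °C should expel CO2 and leave diene 9, whose bis-silyl ketal carbon lies next to the CH(OAr) carbon. Loss of Me3SiOH across these two carbons, or hydrolytic collapse of the ketal to the 2,4-dienone and enolization of the same C–H, aromatizes ring A to silyl ether 10 or directly to 11, and the acid work-up frees the phenol; the aryloxy group is kept because it sits on the carbon that gives up the proton and not on the ketal carbon. The step needs head-to-tail regioselectivity, which the matched polarization of both partners secures (it is the orientation found for vinyl ethers with 3-bromo-2-pyranone), and chemoselectivity for cycloaddition over addition–elimination at the C4 bromide, which neutral, Lewis-acid-free conditions in toluene should favour. The three stereocenters of 8 and the one of 9 are destroyed on aromatization, so no stereocontrol is needed.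

**Compound list**
1 | 2,4-dibromophenol | Oc1ccc(Br)cc1Br | starting material
2 | (2,4-dibromophenoxy)acetic acid | OC(=O)COc1ccc(Br)cc1Br | intermediate
3 | trimethylsilyl (2,4-dibromophenoxy)acetate (not isolated) | C[Si](C)(C)OC(=O)COc1ccc(Br)cc1Br | intermediate
4 | 2-(2,4-dibromophenoxy)-1,1-bis(trimethylsilyloxy)ethene | C[Si](C)(C)OC(=COc1ccc(Br)cc1Br)O[Si](C)(C)C | intermediate
5 | 4-hydroxy-2H-pyran-2-one | O=C1C=C(O)C=CO1 | starting material
6 | 3-bromo-4-hydroxy-2H-pyran-2-one | O=C1OC=CC(O)=C1Br | intermediate
7 | 3,4-dibromo-2H-pyran-2-one | O=C1OC=CC(Br)=C1Br | intermediate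
8 | 4,8-dibromo-6-(2,4-dibromophenoxy)-5,5-bis(trimethylsilyloxy)-2-oxabicyclo[2.2.2]oct-7-en-3-one (racemic, endo/exo mixture at C6; not isolated) | O=C1OC2C=C(Br)C1(Br)C(O[Si](C)(C)C)(O[Si](C)(C)C)C2Oc1ccc(Br)cc1Br | intermediate
9 | 1,2-dibromo-5-(2,4-dibromophenoxy)-6,6-bis(trimethylsilyloxy)cyclohexa-1,3-diene (racemic; not isolated) | BrC1=C(Br)C=CC(Oc2ccc(Br)cc2Br)C1(O[Si](C)(C)C)O[Si](C)(C)C | intermediate
10 | [2,3-dibromo-6-(2,4-dibromophenoxy)phenoxy]trimethylsilane (not isolated) | C[Si](C)(C)Oc1c(Oc2ccc(Br)cc2Br)ccc(Br)c1Br | intermediate
11 | 2,3-dibromo-6-(2,4-dibromophenoxy)phenol | Oc1c(Oc2ccc(Br)cc2Br)ccc(Br)c1Br | target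

Total step count: 5. Longest linear sequence: 3 steps (1 → 2 → 4 → 11, or 5 → 6 → 7 → 11).

**Steps most likely to fail**

1. Step 5 (cycloaddition and aromatization). The ketene acetal may add in conjugate fashion to C4 or C6 of the pyranone, with loss of bromide or ring opening, faster than it cycloadds; or aryloxide may ionize from diene 9 before the ketal collapses. The fallback builds ring A as a cyclohexane-1,3-dione and aromatizes it late. It sets out from 1: alkylation with chloroacetone (K2CO3, acetone, reflux) would give 1-(2,4-dibromophenoxy)propan-2-one F1. Consecutive Michael addition at the aryloxy-bearing methylene and Claisen cyclization from the methyl group with methyl acrylate (KOC(CH3)3, THF, 0 °C → rt) would give 4-(2,4-dibromophenoxy)cyclohexane-1,3-dione F2. N-Bromosuccinimide (CH2Cl2, 0 °C) would give 2-bromo-4-(2,4-dibromophenoxy)cyclohexane-1,3-dione F3. Oxalyl bromide with catalytic DMF should replace the enol oxygen at the carbonyl carbon remote from the aryloxy-bearing carbon by bromine, to give 2,3-dibromo-6-(2,4-dibromophenoxy)cyclohex-2-en-1-one F4. Dehydrogenation with DDQ (dioxane, 100 °C) would come back to the route at 11.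

2. Step 4 (hydroxyl to bromide on the pyranone). The electron-poor pyranone may be opened at C6 or C2 by bromide or by the formamidinium reagent, or the exchange at C4 next to the C3 bromine may stay incomplete in the acidic medium. The fallback separates activation from substitution. It sets out from 6: Tf2O and 2,6-lutidine (CH2Cl2, −40 °C) would give 3-bromo-2-oxo-2H-pyran-4-yl trifluoromethanesulfonate F5. LiBr in acetone at rt would then replace the sulfonate by addition–elimination under neutral conditions and come back to the route at 7.

3. Step 2 (bis-silyl ketene acetal). The ester enolate may be silylated at carbon or fragment to the aryloxyketene, and the bis-trimethylsilyl acetal may hydrolyse during isolation. The fallback uses a more robust mixed acetal and a terminal demethylation. It sets out from 2: Fischer esterification (MeOH, H2SO4) would give methyl (2,4-dibromophenoxy)acetate F6. LiN(SiMe3)2 and t-BuMe2SiCl (THF/DMPU, −78 °C) would give the distillable tert-butyl{[2-(2,4-dibromophenoxy)-1-methoxyethenyl]oxy}dimethylsilane F7 (E/Z mixture). Cycloaddition with 7 under the conditions of step 5, with loss of CO2 and silanol, would give 1,2-dibromo-4-(2,4-dibromophenoxy)-3-methoxybenzene F8, together with some 11 where methanol is lost instead. BBr3 (CH2Cl2, −78 → 0 °C) would cleave the methyl ether, leave the diaryl ether intact and come back to the route at 11.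

**Further compounds**
F1 | step 5 | 1-(2,4-dibromophenoxy)propan-2-one | CC(=O)COc1ccc(Br)cc1Br
F2 | step 5 | 4-(2,4-dibromophenoxy)cyclohexane-1,3-dione (racemic) | O=C1CC(=O)C(Oc2ccc(Br)cc2Br)CC1
F3 | step 5 | 2-bromo-4-(2,4-dibromophenoxy)cyclohexane-1,3-dione (racemic, enolized in solution) | O=C1CCC(Oc2ccc(Br)cc2Br)C(=O)C1Br
F4 | step 5 | 2,3-dibromo-6-(2,4-dibromophenoxy)cyclohex-2-en-1-one (racemic) | O=C1C(Oc2ccc(Br)cc2Br)CCC(Br)=C1Br
F5 | step 4 | 3-bromo-2-oxo-2H-pyran-4-yl trifluoromethanesulfonate | O=C1OC=CC(OS(=O)(=O)C(F)(F)F)=C1Br
F6 | step 2 | methyl (2,4-dibromophenoxy)acetate | COC(=O)COc1ccc(Br)cc1Br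
F7 | step 2 | tert-butyl{[2-(2,4-dibromophenoxy)-1-methoxyethenyl]oxy}dimethylsilane (E/Z mixture) | COC(=COc1ccc(Br)cc1Br)O[Si](C)(C)C(C)(C)C
F8 | step 2 | 1,2-dibromo-4-(2,4-dibromophenoxy)-3-methoxybenzene | COc1c(Oc2ccc(Br)cc2Br)ccc(Br)c1Br
A1 | direct plan | 2,4-dibromophenyl formate | O=COc1ccc(Br)cc1Br
A2 | direct plan | 1,2-dibromo-4-fluorobenzene | Fc1ccc(Br)c(Br)c1
A3 | direct plan | 2,3-dibromo-6-fluorobenzaldehyde | O=Cc1c(F)ccc(Br)c1Br
A4 | direct plan | 2,3-dibromo-6-(2,4-dibromophenoxy)benzaldehyde | O=Cc1c(Oc2ccc(Br)cc2Br)ccc(Br)c1Br
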